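Late in the amber run the right-handed substrate read 29% at 5.00 min and 30% at 8.00 min, so I answered your quick question about the new flask from there. Your hunch was that its 2.0 mM of precatalyst would carry it to the end, but I did not expect that, because the flask holds less partner than substrate. That makes partner the limiting reagent if one partner serves one substrate.

the same everywhere: left-handed substrate 0.20 M; right-handed substrate 0.20 M

| charge | partner | protic impurity | precatalyst | remark | time |
|---|---|---|---|---|---|
| amber | 0.24 M | 0.010 M | 1 mM | run made earlier |  |
| violet | 0.24 M | 0.010 M | 1.5 mM | run made earlier |  |
| grey | 0.12 M | 0.010 M | 2 mM | run made earlier |  |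
| flask | 0.240 M | 0.0100 M | 2.0 mM |  | 10 min |

| run | time / min | left-handed substrate / % | right-handed substrate / % |
|---|---|---|---|
| amber | 1.00 | 36 | 43 |
| amber | 3.00 | 21 | 35 |
| amber | 5.00 | 20 | 29 |
| amber | 8.00 | 16 | 30 |
| violet | 2.00 | 19 | 34 |
| violet | 4.00 | 16 | 31 |
| violet | 6.00 | 19 | 30 |
| violet | 8.00 | 12 | 25 |
| grey | 1.00 | 39 | 45 |
| grey | 3.00 | 35 | 40 |
| grey | 5.00 | 32 | 44 |
| grey | 8.00 | 26 | 41 |

(scatter of a reading: 2 percentage points)

1. part of the left-handed substrate and right-handed substrate charged together that has reacted at 10 min
2. excess of left-handed product over right-handed product in the product at 10 min
3. excess of right-handed substrate over left-handed substrate among what is left of the two at 10 min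

- free catalyst is single-handed; left-handed substrate and right-handed substrate are mirror images of each other, charged as a racemate, each of them at the stated concentration
- the earlier runs were read with a standard deviation of 2 percentage points
- an excess is the difference of the two amounts in percent of their sum
- an excess is below zero if the other one leads

At 8.00 min, the readings put 54.0% reacted in amber against 33.0% in grey, which had half the partner and twice the precatalyst. I let the impurity take its whole charge of partner, so I reckoned that the flask would stop near 57.5% reacted, and I assumed it would get there in the time.

For the split I divided one substrate's rate by the other's, assuming each falls in proportion to itself on the same partner and catalyst, so that time drops out. What remains is the selectivity factor: the logarithm of the left-handed substrate's surviving share of its charge over the same logarithm for the right-handed substrate. The amber and violet readings at 8.00 min averaged 2.14, a reading that carries their scatter.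

At that conversion it gave me 28.0% right-handed and 14.5% left-handed substrate. So I expected a substrate excess of 32.0% and a product excess of 23.6%.

The forecast, above me on both excesses, gave 57% reacted, 26% and 34%, holding that “partner is consumed stoichiometrically and limits conversion”.

The flask gave 57.6% reacted, a product excess of 25.3% and a substrate excess of 34.3%.

    partner + free catalyst + left-handed substrate → free catalyst + left-handed product (k = 100 M⁻² s⁻¹)
    partner + free catalyst + right-handed substrate → free catalyst + right-handed product (k = 44.0 M⁻² s⁻¹)
    free catalyst → spent catalyst (k = 0.00390 s⁻¹)
    partner + precatalyst → free catalyst + spent reagent (k = 0.0660 M⁻¹ s⁻¹)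
    partner + protic impurity → quenched reagent (k = 0.0410 M⁻¹ s⁻¹)

At 10.0 min the flask held 28.5% of right-handed substrate, which my factor turned into 15.0% of left-handed substrate, where 13.9% stood. In the neighbouring flask, the same but with 0.41 M of partner, the 8.66% of right-handed substrate at that time gave 1.16% of left-handed substrate by the same factor, where 0.929% stood. That neighbour reached 90.4% reacted, its product excess fell to 8.55%, and its substrate excess rose to 80.6%.

The readings come from a simulation on assumed constants; noise was put on by code.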